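## Retrosynthetic overview

1. Kuraridin (16) comes from its tetra-MOM ether 15 by acetal cleavage. No ring is constructed: both benzene rings derive from resorcinol through the common bis-MOM ether 2.
2. The aryl–C(=O) bond is made by adding ortho-lithiated lavandulyl arene 11 to cinnamoyl Weinreb amide 14, itself a Heck product of bromide 12 and N-methoxy-N-methylacrylamide.
3. Key bond, ArCH2–C2'' (the stereocentre): a Cu-catalysed enantioselective SN2' coupling of benzylic boronate 6 with (E)-allylic phosphate 10 builds the lavandulyl chain, its isopropenyl group and the (R) centre in one step.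
4. Boronate 6 comes from 2 by Ir C–H borylation/oxidation, O-methylation, directed ortho-metalation/borylation and Matteson homologation.
5. Phosphate 10 comes from propargyl alcohol by Zr-catalysed carboalumination and Pd-catalysed coupling with prenyl chloride.

Assumptions: the stereocentre in the SMILES is read as (R) (CIP order: isopropenyl > CH2Ar > CH2CH=CMe2 > H); a one-pot sequence giving a single isolated product (Steps 2 and 6) is counted as one step.

## Route

**Step 1**
Reactants: 1 resorcinol
Product: 2 1,3-bis(methoxymethoxy)benzene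
Conditions: NaH (2.4 equiv), MOMCl (2.4 equiv), DMF, 0 °C → rt
Reagents that add atoms: chloromethyl methyl ether, COCCl
Why: O-alkylation of both phenoxides (MOM protection); the MOM groups later serve as ortho-directing groups.

**Step 2**
Reactants: 2 1,3-bis(methoxymethoxy)benzene
Product: 3 3,5-bis(methoxymethoxy)phenol
Conditions: [Ir(OMe)(cod)]2 (1.5 mol%), dtbpy (3 mol%), B2pin2 (0.7 equiv), THF, 80 °C; then 3 M aq NaOH, 30% H2O2, 0 °C → rt (one pot)
Reagents that add atoms: bis(pinacolato)diboron, CC1(C)OB(OC1(C)C)B1OC(C)(C)C(C)(C)O1 (Bpin is installed and replaced in the same pot); hydrogen peroxide, OO (phenol oxygen)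
Why: sterically controlled Ir-catalysed aromatic C–H borylation occurs only at C5, the one C–H not ortho to a substituent, and basic peroxide oxidation of the C–B bond leaves the MOM acetals intact.

**Step 3**
Reactants: 3 3,5-bis(methoxymethoxy)phenol
Product: 4 1-methoxy-3,5-bis(methoxymethoxy)benzene
Conditions: MeI, K2CO3, acetone, 56 °C
Reagents that add atoms: iodomethane, CI
Why: Williamson O-methylation of the only free phenol.

**Step 4**
Reactants: 4 1-methoxy-3,5-bis(methoxymethoxy)benzene
Product: 5 2-[4-methoxy-2,6-bis(methoxymethoxy)phenyl]-4,4,5,5-tetramethyl-1,3,2-dioxaborolane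
Conditions: n-BuLi (1.1 equiv), THF, 0 °C, 1 h; then i-PrOBpin, −78 °C → rt; aq NH4Cl
Reagents that add atoms: 2-isopropoxy-4,4,5,5-tetramethyl-1,3,2-dioxaborolane, CC(C)OB1OC(C)(C)C(C)(C)O1
Why: directed ortho-metalation; the C–H flanked by two OMOM groups (stronger directors than OMe) is lithiated preferentially, and the aryllithium is trapped as the boronic ester.

**Step 5**
Reactants: 5 aryl boronic ester
Product: 6 2-{[4-methoxy-2,6-bis(methoxymethoxy)phenyl]methyl}-4,4,5,5-tetramethyl-1,3,2-dioxaborolane
Conditions: BrCH2Cl (1.3 equiv), n-BuLi (1.2 equiv, added last), THF, −78 °C → rt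
Reagents that add atoms: bromochloromethane, ClCBr (CH2)
Why: Matteson homologation; LiCH2Cl adds to boron and the electron-rich aryl group undergoes 1,2-migration with loss of chloride, inserting one CH2.

**Step 6**
Reactants: 7 prop-2-yn-1-ol; 8 1-chloro-3-methylbut-2-ene (prenyl chloride)
Product: 9 (2E)-2,6-dimethylhepta-2,5-dien-1-ol
Conditions: Me3Al (3 equiv), Cp2ZrCl2 (25 mol%), CH2Cl2, 0 °C → rt; then 8, Pd(PPh3)4 (5 mol%), THF, rt; Rochelle salt work-up
Reagents that add atoms: trimethylaluminium, C[Al](C)C (CH3)
Why: Negishi Zr-catalysed syn-carboalumination puts Me on the internal carbon and Al on the terminal one, and Pd-catalysed alkenyl–allyl coupling at the unhindered prenyl terminus proceeds with retention, fixing the (E) geometry.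

**Step 7**
Reactants: 9 (2E)-2,6-dimethylhepta-2,5-dien-1-ol
Product: 10 diethyl (2E)-2,6-dimethylhepta-2,5-dien-1-yl phosphate
Conditions: ClP(O)(OEt)2, pyridine, DMAP (cat.), CH2Cl2, 0 °C
Reagents that add atoms: diethyl chlorophosphate, CCOP(=O)(Cl)OCC
Why: O-phosphorylation of a primary allylic alcohol gives the leaving group used in Cu-catalysed allylic substitution.

**Step 8**
Reactants: 6 benzylic boronate (1.0 equiv); 10 allylic phosphate (1.3 equiv)
Product: 11 5-methoxy-1,3-bis(methoxymethoxy)-2-[(2R)-5-methyl-2-(prop-1-en-2-yl)hex-4-en-1-yl]benzene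
Conditions: CuCl (10 mol%), chiral sulfonate-bearing 4,5-diphenylimidazolinium salt (NHC precursor, 11 mol%; the antipode that directs attack to the Si face of C3 of 10, identified in a pilot run by chiral HPLC and correlation), NaOMe (1.5 equiv), THF, 22 → 40 °C, Ar
Reagents that add atoms: none
Why: Proposed new method: enantioselective Cu-catalysed SN2' allylic substitution with a benzylic pinacol boronate. NaOMe turns 6 into a borate that transfers the electron-rich benzyl group to the sulfonate-NHC–Cu–OMe complex; a Na+ bridge between the ligand sulfonate and the phosphate P=O orients the (E)-phosphate so that benzyl–Cu adds anti to the leaving group at C3 on its Si face (Cu(III) σ-allyl, then reductive elimination), giving the branched product with the (R) stereocentre and the isopropenyl group. The closest known reaction type is NHC–Cu-catalysed enantioselective allylic substitution of di- and trisubstituted allylic phosphates with allyl-, aryl-, alkenyl- and diborylmethane B(pin) reagents or alkyl-9-BBN; to my knowledge a simple benzylic B(pin) nucleophile, here a 2,6-dioxygenated one, has not been shown in this manifold.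

**Step 9**
Reactants: 2 1,3-bis(methoxymethoxy)benzene
Product: 12 1-bromo-2,4-bis(methoxymethoxy)benzene
Conditions: NBS (1.0 equiv), MeCN, 0 °C → rt
Reagents that add atoms: N-bromosuccinimide, O=C1CCC(=O)N1Br (Br)
Why: electrophilic aromatic bromination at C4, para to one OMOM and ortho to the other, the most activated accessible position.

**Step 10**
Reactants: 12 1-bromo-2,4-bis(methoxymethoxy)benzene; 13 N-methoxy-N-methylprop-2-enamide
Product: 14 (2E)-3-[2,4-bis(methoxymethoxy)phenyl]-N-methoxy-N-methylprop-2-enamide
Conditions: Pd2(dba)3 (1.5 mol%), P(t-Bu)3·HBF4 (6 mol%), Cy2NMe, dioxane, 80 °C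
Reagents that add atoms: none
Why: Mizoroki–Heck arylation of the acrylamide; syn-insertion and syn-β-hydride elimination give the (E)-cinnamamide.

**Step 11**
Reactants: 11 (R)-lavandulyl arene; 14 cinnamoyl Weinreb amide (1.2 equiv)
Product: 15 (2E)-3-[2,4-bis(methoxymethoxy)phenyl]-1-{6-methoxy-2,4-bis(methoxymethoxy)-3-[(2R)-5-methyl-2-(prop-1-en-2-yl)hex-4-en-1-yl]phenyl}prop-2-en-1-one
Conditions: n-BuLi (1.1 equiv), TMEDA, THF, −20 → 0 °C, 1 h; then 14, −78 → −20 °C; cold aq NH4Cl quench
Reagents that add atoms: none
Why: directed ortho-metalation at the only ring C–H (flanked by OMOM and OMe) followed by Weinreb ketone synthesis; the chelated tetrahedral intermediate stops at the ketone and 1,2-addition keeps the (E)-enone. Ring lithiation is much faster than allylic deprotonation, so the stereocentre is untouched.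

**Step 12**
Reactants: 15 tetra-MOM chalcone
Product: 16 kuraridin, (2E)-1-{2,4-dihydroxy-6-methoxy-3-[(2R)-5-methyl-2-(prop-1-en-2-yl)hex-4-en-1-yl]phenyl}-3-(2,4-dihydroxyphenyl)prop-2-en-1-one
Conditions: conc. HCl diluted to about 1.5 M in MeOH, rt → 40 °C, dark, Ar; stop at full conversion
Reagents that add atoms: none
Why: acid-catalysed methanolysis of the four aryl MOM acetals under mild conditions, where the hydrogen-bonded 2'-hydroxychalcone does not close to the flavanone and the non-epimerisable stereocentre is unaffected.

## Compound list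

1 | resorcinol | Oc1cccc(O)c1 | starting material
2 | 1,3-bis(methoxymethoxy)benzene | COCOc1cccc(OCOC)c1 | intermediate
3 | 3,5-bis(methoxymethoxy)phenol | COCOc1cc(O)cc(OCOC)c1 | intermediate
4 | 1-methoxy-3,5-bis(methoxymethoxy)benzene | COCOc1cc(OC)cc(OCOC)c1 | intermediate
5 | 2-[4-methoxy-2,6-bis(methoxymethoxy)phenyl]-4,4,5,5-tetramethyl-1,3,2-dioxaborolane | COCOc1cc(OC)cc(OCOC)c1B1OC(C)(C)C(C)(C)O1 | intermediate
6 | 2-{[4-methoxy-2,6-bis(methoxymethoxy)phenyl]methyl}-4,4,5,5-tetramethyl-1,3,2-dioxaborolane | COCOc1cc(OC)cc(OCOC)c1CB1OC(C)(C)C(C)(C)O1 | intermediate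
7 | prop-2-yn-1-ol | C#CCO | starting material
8 | 1-chloro-3-methylbut-2-ene | CC(C)=CCCl | starting material
9 | (2E)-2,6-dimethylhepta-2,5-dien-1-ol | OC/C(C)=C/CC=C(C)C | intermediate
10 | diethyl (2E)-2,6-dimethylhepta-2,5-dien-1-yl phosphate | CCOP(=O)(OCC)OC/C(C)=C/CC=C(C)C | intermediate
11 | 5-methoxy-1,3-bis(methoxymethoxy)-2-[(2R)-5-methyl-2-(prop-1-en-2-yl)hex-4-en-1-yl]benzene | C=C(C)[C@H](CC=C(C)C)Cc1c(OCOC)cc(OC)cc1OCOC | intermediate
12 | 1-bromo-2,4-bis(methoxymethoxy)benzene | COCOc1ccc(Br)c(OCOC)c1 | intermediate
13 | N-methoxy-N-methylprop-2-enamide | C=CC(=O)N(C)OC | starting material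
14 | (2E)-3-[2,4-bis(methoxymethoxy)phenyl]-N-methoxy-N-methylprop-2-enamide | CON(C)C(=O)/C=C/c1ccc(OCOC)cc1OCOC | intermediate
15 | tetra-O-MOM kuraridin (name as in Step 11) | C=C(C)[C@H](CC=C(C)C)Cc1c(OCOC)cc(OC)c(C(=O)/C=C/c2ccc(OCOC)cc2OCOC)c1OCOC | intermediate
16 | kuraridin | C=C(C)[C@H](CC=C(C)C)Cc1c(O)cc(OC)c(C(=O)/C=C/c2ccc(O)cc2O)c1O | target

## Summary

Total step count: 12.

Longest linear sequence: 8 (Steps 1, 2, 3, 4, 5, 8, 11, 12). The side branches are Steps 6–7 and Steps 9–10.

Steps most likely to fail:

1. **Step 8 (proposed Cu-catalysed enantioselective SN2' benzylation).** Risks are slow B-to-Cu transfer, protodeboronation of 6, and insufficient branched selectivity or ee. Fallback with known chemistry: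
   - Evans deconjugative α-prenylation of (S)-4-benzyl-3-(3-methylbut-2-enoyl)oxazolidin-2-one (NaHMDS, prenyl bromide), then LiBH4, gives (S)-lavandulol. This is spatially the required centre; the descriptor becomes (R) once CH2OH is replaced by CH2Ar.
   - Convert to the iodide (I2, PPh3, imidazole), insert Zn, and run a Pd-catalysed Negishi coupling with 2-bromo-5-methoxy-1,3-bis(methoxymethoxy)benzene (from 4 by ortho-lithiation and bromination) to reach 11.

2. **Step 11 (hindered aryllithium plus enone Weinreb amide).** Risks are N–OMe cleavage of the amide by the basic aryllithium and conjugate addition of released MeNHOMe. Fallback: quench the aryllithium of 11 with N-methoxy-N-methylacetamide to give the acetophenone, then run a Claisen–Schmidt condensation (KOH, EtOH) with 2,4-bis(methoxymethoxy)benzaldehyde, made from 12 by Br/Li exchange and DMF.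

3. **Step 12 (global MOM removal).** Risks are acid-promoted chroman formation from the isopropenyl group and the adjacent phenol, flavanone closure, and alkene hydration. Fallback: change the protecting-group plan from Step 1 to 1-ethoxyethyl acetals (ethyl vinyl ether, PPTS), which still direct ortho-lithiation and are removed at the end with PPTS/MeOH at rt, far milder than MOM cleavage requires.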